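The route rests on cutting the cis C3=C4 unit out of the dihydropyranone ring as acetylene (ring atoms O1 and C2 to C6, side chain C7 to C13). In one flask lithium acetylide opens a terminal epoxide at C5 (C4–C5 bond), then the alkyne terminus is lithiated and carboxylated with CO2 (C3–C2 bond). This exploits the ring alkene lying between the C5 methylene and the C2 carbonyl, while O1 on C6 is the former epoxide oxygen. The precursor is a silyl-protected epoxy alcohol carrying C6, C7 and C8, obtained by Sharpless kinetic resolution. Semihydrogenation and acid then close the lactone, and a late cross-metathesis attaches the diacetoxy side chain.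

Key step: step 4

Remarks: 3-(methoxymethoxy)prop-1-ene (15) is taken as a catalogue compound. Compound 4 is a racemate, and its SMILES shows both enantiomers.

Step 1
Reactants: 1 acrolein; 2 acrolein dimethyl acetal
Product: 4 rac-(3S,4R)-4-methoxyhexa-1,5-dien-3-ol (anti isomer), via E-methoxyallylchromium dichloride 3 (not isolated)
Conditions: CrCl2, Me3SiI, 2, THF, −30 °C; then 1, −30 → 0 °C
Reagents that add atoms: none
Why: Me3SiI turns the acetal into the α-iodo ether, CrCl2 reduces it to the E-γ-methoxyallylchromium reagent 3 (trivalent chromium), and its Nozaki–Hiyama-type 1,2-addition to acrolein through a chair transition state should give the anti relationship of C7 and C8 as the racemate.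

Step 2
Reactants: 4 rac-(3S,4R)-4-methoxyhexa-1,5-dien-3-ol
Product: 5 (1R,2R)-2-methoxy-1-[(2S)-oxiran-2-yl]but-3-en-1-ol
Conditions: Ti(OiPr)4 (20 mol %), D-(−)-diisopropyl tartrate (24 mol %), t-BuOOH (0.45 equiv), 4 Å molecular sieves, CH2Cl2, −20 °C
Reagents that add atoms: tert-butyl hydroperoxide, CC(C)(C)OO
Why: Sharpless asymmetric epoxidation run as a kinetic resolution: with D-(−)-diisopropyl tartrate the (3S,4R) enantiomer should react fast on the face that gives the erythro epoxy alcohol, which sets C6 by reagent control and leaves the (3R,4S) alcohol unreacted.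

Step 3
Reactants: 5 (1R,2R)-2-methoxy-1-[(2S)-oxiran-2-yl]but-3-en-1-ol
Product: 6 tert-butyl{[(1R,2R)-2-methoxy-1-[(2S)-oxiran-2-yl]but-3-en-1-yl]oxy}dimethylsilane
Conditions: TBSCl, imidazole, DMAP (cat.), DMF, rt
Reagents that add atoms: tert-butyldimethylsilyl chloride, CC(C)(C)[Si](C)(C)Cl
Why: Standard silylation of the secondary alcohol, which blocks Payne rearrangement of the epoxy alcohol in the basic key step and touches neither the epoxide nor any stereocenter.

Step 4
Reactants: 6 tert-butyl{[(1R,2R)-2-methoxy-1-[(2S)-oxiran-2-yl]but-3-en-1-yl]oxy}dimethylsilane; 7 acetylene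
Product: 11 (5S,6S,7R)-6-[(tert-butyldimethylsilyl)oxy]-5-hydroxy-7-methoxynon-8-en-2-ynoic acid, via lithium acetylide 8 (not isolated), via lithium homopropargylic alkoxide 9 (not isolated), via dilithium alkynide alkoxide 10 (not isolated)
Conditions: 7, n-BuLi, THF, −78 °C; BF3·OEt2, then 6, −78 °C; n-BuLi (excess), −78 °C; CO2, −78 → 0 °C; aq. HCl to pH 3
Reagents that add atoms: carbon dioxide, O=C=O
Why: Lithium acetylide 8 opens the BF3-activated terminal epoxide of 6 by SN2 attack at the CH2 carbon C5, which forms C4–C5 and leaves the C6–O bond and its configuration untouched; n-BuLi then lithiates the alkyne terminus of alkoxide 9, and the alkynyllithium 10 adds to CO2, which forms C3–C2. The closest known reaction types are the BF3-mediated alkynylation of epoxides (Yamaguchi–Hirao) and the carboxylation of dilithiated homopropargylic alcohols, run here back to back so that acetylene acts as a two-ended linchpin for C3 and C4. No ring is closed in this step; the lactone ring closes in step 5 once the triple bond has been reduced to the cis alkene. No stereocenter is created, and C6, C7 and C8 pass through unchanged. The step needs regioselective opening at C5 and carboxylation at carbon: the first is secured by the unhindered primary epoxide carbon next to a C6 shielded by the silyloxy-bearing C7, the second by the fact that any carbonate formed at the C6 alkoxide loses CO2 again on acidic work-up. A silyl shift from the C7 to the C6 oxygen under the basic conditions would do no harm, since step 5 removes the silyl group before the lactone closes.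

Step 5
Reactants: 11 (5S,6S,7R)-6-[(tert-butyldimethylsilyl)oxy]-5-hydroxy-7-methoxynon-8-en-2-ynoic acid
Product: 14 (6S)-6-[(1S,2R)-1-hydroxy-2-methoxybut-3-en-1-yl]-5,6-dihydro-2H-pyran-2-one, via Z-hydroxy acid 12 (not isolated), via silyl-protected lactone 13 (not isolated)
Conditions: H2 (1 atm), Pd/CaCO3 poisoned with Pb(OAc)2, quinoline, EtOAc, rt; filter; aq. HF, MeCN, 0 °C → rt
Reagents that add atoms: none
Why: Syn addition of hydrogen on the poisoned palladium surface should give the Z-enoic acid 12 (Lindlar semihydrogenation, the alkyne reacting ahead of the terminal vinyl group), and aqueous HF then closes the six-membered lactone through the C6 hydroxyl and cleaves the silyl ether without touching the stereocenters.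

Step 6
Reactants: 15 3-(methoxymethoxy)prop-1-ene; 16 acetaldehyde
Product: 20 (2R,3R)-3-(methoxymethoxy)pent-4-en-2-ol, via Z-alkoxyallyllithium 17 (not isolated), via Z-alkoxyallyl diisopinocampheylborane 18 (not isolated), via borinate ester 19 (not isolated)
Conditions: sec-BuLi, THF, −78 °C; (−)-Ipc2BOMe; BF3·OEt2; 16, −78 °C; NaOH, H2O2, rt
Reagents that add atoms: none
Why: Brown γ-alkoxyallylboration: the chelated Z-allyllithium 17 is trapped on boron, the Z-allylborane 18 adds to acetaldehyde through a chair Zimmerman–Traxler transition state to give the syn pair C11/C12, and the isopinocampheyl groups derived from (+)-α-pinene should select the aldehyde face that gives (2R,3R).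

Step 7
Reactants: 20 (2R,3R)-3-(methoxymethoxy)pent-4-en-2-ol
Product: 21 (2R,3R)-pent-4-ene-2,3-diol
Conditions: ZnBr2, n-PrSH, CH2Cl2, 0 °C → rt
Reagents that add atoms: none
Why: ZnBr2-activated cleavage of the methoxymethyl ether with the thiol as trap for the CH2OMe unit, which avoids closure to a cyclic formal with the neighbouring hydroxyl and touches no stereocenter.

Step 8
Reactants: 21 (2R,3R)-pent-4-ene-2,3-diol
Product: 22 (3R,4R)-pent-1-ene-3,4-diyl diacetate
Conditions: Ac2O, pyridine, DMAP (cat.), CH2Cl2, rt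
Reagents that add atoms: acetic anhydride, CC(=O)OC(C)=O
Why: DMAP-catalysed acyl transfer acetylates both secondary alcohols with retention at C11 and C12.

Step 9
Reactants: 14 (6S)-6-[(1S,2R)-1-hydroxy-2-methoxybut-3-en-1-yl]-5,6-dihydro-2H-pyran-2-one; 22 (3R,4R)-pent-1-ene-3,4-diyl diacetate
Product: 23 (6S)-6-[(1S,2R,3E,5R,6R)-5,6-diacetoxy-1-hydroxy-2-methoxyhept-3-en-1-yl]-5,6-dihydro-2H-pyran-2-one
Conditions: 22 (4 equiv), second-generation Hoveyda–Grubbs catalyst RuCl2(H2IMes)(=CH–C6H4-2-OiPr) (10 mol %), CH2Cl2, 40 °C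
Reagents that add atoms: none
Why: Olefin cross-metathesis of the two terminal alkenes with loss of ethene should give the E geometry of C9=C10 as the thermodynamic outcome for two allylic-branched partners, while the electron-poor endocyclic C3=C4 bond of the lactone stays out of the reaction.

Compound list
1 | acrolein (prop-2-enal) | C=CC=O | starting material
2 | acrolein dimethyl acetal (3,3-dimethoxyprop-1-ene) | C=CC(OC)OC | starting material
3 | (E)-(3-methoxyprop-2-en-1-yl)chromium dichloride (trivalent chromium) | CO/C=C/C[Cr](Cl)Cl | intermediate (not isolated)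
4 | rac-(3S,4R)-4-methoxyhexa-1,5-dien-3-ol (anti isomer; both enantiomers shown) | CO[C@H](C=C)[C@@H](O)C=C.CO[C@@H](C=C)[C@H](O)C=C | intermediate
5 | (1R,2R)-2-methoxy-1-[(2S)-oxiran-2-yl]but-3-en-1-ol | CO[C@H](C=C)[C@@H](O)[C@@H]1CO1 | intermediate
6 | tert-butyl{[(1R,2R)-2-methoxy-1-[(2S)-oxiran-2-yl]but-3-en-1-yl]oxy}dimethylsilane | CO[C@H](C=C)[C@@H](O[Si](C)(C)C(C)(C)C)[C@@H]1CO1 | intermediate
7 | acetylene (ethyne) | C#C | starting material
8 | lithium acetylide | [Li+].[C-]#C | intermediate (not isolated)
9 | lithium (4S,5S,6R)-5-[(tert-butyldimethylsilyl)oxy]-6-methoxyoct-7-en-1-yn-4-olate | CO[C@H](C=C)[C@@H](O[Si](C)(C)C(C)(C)C)[C@@H]([O-])CC#C.[Li+] | intermediate (not isolated)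
10 | dilithium (4S,5S,6R)-5-[(tert-butyldimethylsilyl)oxy]-6-methoxyoct-7-en-1-yn-1-id-4-olate | CO[C@H](C=C)[C@@H](O[Si](C)(C)C(C)(C)C)[C@@H]([O-])CC#[C-].[Li+].[Li+] | intermediate (not isolated)
11 | (5S,6S,7R)-6-[(tert-butyldimethylsilyl)oxy]-5-hydroxy-7-methoxynon-8-en-2-ynoic acid | CO[C@H](C=C)[C@@H](O[Si](C)(C)C(C)(C)C)[C@@H](O)CC#CC(=O)O | intermediate
12 | (2Z,5S,6S,7R)-6-[(tert-butyldimethylsilyl)oxy]-5-hydroxy-7-methoxynona-2,8-dienoic acid | CO[C@H](C=C)[C@@H](O[Si](C)(C)C(C)(C)C)[C@@H](O)C/C=C\C(=O)O | intermediate (not isolated)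
13 | (6S)-6-[(1S,2R)-1-[(tert-butyldimethylsilyl)oxy]-2-methoxybut-3-en-1-yl]-5,6-dihydro-2H-pyran-2-one | CO[C@H](C=C)[C@@H](O[Si](C)(C)C(C)(C)C)[C@@H]1CC=CC(=O)O1 | intermediate (not isolated)
14 | (6S)-6-[(1S,2R)-1-hydroxy-2-methoxybut-3-en-1-yl]-5,6-dihydro-2H-pyran-2-one | CO[C@H](C=C)[C@@H](O)[C@@H]1CC=CC(=O)O1 | intermediate
15 | 3-(methoxymethoxy)prop-1-ene (allyl methoxymethyl ether) | C=CCOCOC | starting material
16 | acetaldehyde | CC=O | starting material
17 | [(Z)-3-(methoxymethoxy)prop-2-en-1-yl]lithium | COCO/C=C\[CH2-].[Li+] | intermediate (not isolated)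
18 | [(Z)-3-(methoxymethoxy)prop-2-en-1-yl]bis[(1R,2S,3R,5R)-2,6,6-trimethylbicyclo[3.1.1]heptan-3-yl]borane | COCO/C=C\CB([C@@H]1C[C@@H]2C[C@H]([C@H]1C)C2(C)C)[C@@H]1C[C@@H]2C[C@H]([C@H]1C)C2(C)C | intermediate (not isolated)
19 | (2R,3R)-3-(methoxymethoxy)pent-4-en-2-yl bis[(1R,2S,3R,5R)-2,6,6-trimethylbicyclo[3.1.1]heptan-3-yl]borinate | C=C[C@@H](OCOC)[C@@H](C)OB([C@@H]1C[C@@H]2C[C@H]([C@H]1C)C2(C)C)[C@@H]1C[C@@H]2C[C@H]([C@H]1C)C2(C)C | intermediate (not isolated)
20 | (2R,3R)-3-(methoxymethoxy)pent-4-en-2-ol | C=C[C@@H](OCOC)[C@@H](C)O | intermediate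
21 | (2R,3R)-pent-4-ene-2,3-diol | C=C[C@@H](O)[C@@H](C)O | intermediate
22 | (3R,4R)-pent-1-ene-3,4-diyl diacetate | C=C[C@@H](OC(C)=O)[C@@H](C)OC(C)=O | intermediate
23 | (6S)-6-[(1S,2R,3E,5R,6R)-5,6-diacetoxy-1-hydroxy-2-methoxyhept-3-en-1-yl]-5,6-dihydro-2H-pyran-2-one | CO[C@H](/C=C/[C@@H](OC(C)=O)[C@@H](C)OC(C)=O)[C@@H](O)[C@@H]1CC=CC(=O)O1 | target

Total step count: 9
Longest linear sequence: 6 (steps 1, 2, 3, 4, 5 and 9)

Steps most likely to fail

Step 4. The second lithiation may stay incomplete because n-BuLi is consumed by the boron species left from the epoxide opening, so that the alkynol is returned without the carboxyl group. The fallback reverses the order of the two bond formations in the same flask and sets out from 6 and 7. Lithium acetylide in THF at −78 °C is treated with one equivalent of CO2 to give lithium propiolate F1, and LiN(iPr)2 converts it into dilithium propiolate F2. F2 opens epoxide 6 at C5 in THF/DMPU (−20 °C → rt), and acidification brings the route back at 11.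

Step 9. Both olefins carry an allylic oxygen and an allylic branch, so initiation and turnover may be slow and homodimerisation of 22 or catalyst decay may outrun the cross reaction. The fallback uses a more reactive partner and moves the acetylation behind the coupling. It sets out from silyl-protected lactone 13, isolated by closing crude 12 with catalytic TsOH in CH2Cl2 in place of the HF treatment, and from diol 21. Cross-metathesis of 13 with the free allylic diol 21 (same ruthenium catalyst, CH2Cl2, 40 °C) should give the silyl-protected diol lactone F3. Acetylation (Ac2O, pyridine, DMAP) gives the silyl-protected diacetate F4, and aq. HF in MeCN removes the silyl group and brings the route back at 23.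

Step 2. The methoxy oxygen next to the carbinol may bind titanium and lower the rate difference between the enantiomers of 4, and the long reaction time may let isopropoxide open the terminal epoxide. The resolution also discards half of the material. The fallback takes C6 from the chiral pool and sets out from 2 and commercial (S)-glyceraldehyde acetonide F5. The chromium reagent 3 of step 1 adds to F5 under Felkin–Anh control and with anti simple selectivity to give the all-anti adduct F6. TBSCl and imidazole give silyl ether F7, and aq. AcOH removes the acetonide to give diol F8. TsCl, Et3N and catalytic Bu2SnO sulfonylate the primary hydroxyl to give tosylate F9, and K2CO3 in MeOH closes the epoxide with retention at C6, which brings the route back at 6.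

Further compounds
F1 | step 4 | lithium propiolate | C#CC(=O)[O-].[Li+]
F2 | step 4 | dilithium propiolate (lithium 3-lithioprop-2-ynoate) | [Li+].[Li+].[C-]#CC(=O)[O-]
F3 | step 9 | (6S)-6-[(1S,2R,3E,5R,6R)-1-[(tert-butyldimethylsilyl)oxy]-5,6-dihydroxy-2-methoxyhept-3-en-1-yl]-5,6-dihydro-2H-pyran-2-one | CO[C@H](/C=C/[C@@H](O)[C@@H](C)O)[C@@H](O[Si](C)(C)C(C)(C)C)[C@@H]1CC=CC(=O)O1
F4 | step 9 | (6S)-6-[(1S,2R,3E,5R,6R)-5,6-diacetoxy-1-[(tert-butyldimethylsilyl)oxy]-2-methoxyhept-3-en-1-yl]-5,6-dihydro-2H-pyran-2-one | CO[C@H](/C=C/[C@@H](OC(C)=O)[C@@H](C)OC(C)=O)[C@@H](O[Si](C)(C)C(C)(C)C)[C@@H]1CC=CC(=O)O1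
F5 | step 2 | (4S)-2,2-dimethyl-1,3-dioxolane-4-carbaldehyde ((S)-glyceraldehyde acetonide) | O=C[C@@H]1COC(C)(C)O1
F6 | step 2 | (1R,2R)-1-[(4S)-2,2-dimethyl-1,3-dioxolan-4-yl]-2-methoxybut-3-en-1-ol | CO[C@H](C=C)[C@@H](O)[C@@H]1COC(C)(C)O1
F7 | step 2 | tert-butyl{[(1R,2R)-1-[(4S)-2,2-dimethyl-1,3-dioxolan-4-yl]-2-methoxybut-3-en-1-yl]oxy}dimethylsilane | CO[C@H](C=C)[C@@H](O[Si](C)(C)C(C)(C)C)[C@@H]1COC(C)(C)O1
F8 | step 2 | (2S,3S,4R)-3-[(tert-butyldimethylsilyl)oxy]-4-methoxyhex-5-ene-1,2-diol | CO[C@H](C=C)[C@@H](O[Si](C)(C)C(C)(C)C)[C@@H](O)CO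
F9 | step 2 | (2S,3S,4R)-3-[(tert-butyldimethylsilyl)oxy]-2-hydroxy-4-methoxyhex-5-en-1-yl 4-methylbenzenesulfonate | CO[C@H](C=C)[C@@H](O[Si](C)(C)C(C)(C)C)[C@@H](O)COS(=O)(=O)c1ccc(C)cc1
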